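Read at 40 h, a fed flask shows what came in minus what still stands unconverted, so the standing part is the thing to watch, and turnovers count it.

| flask | substrate | free catalyst | remark | time |
|---|---|---|---|---|
| south-east | 3.7 mM (fed, over 40 h) | 0.12 mM | run made earlier; the fed solution adds 0.20 times the starting volume |  |
| north-east | 24 mM (fed, over 40 h) | 0.12 mM | run made earlier; the fed solution adds 0.20 times the starting volume |  |
| north-west | 10 mM (fed, over 40 h) | 0.049 mM | run made earlier; the fed solution adds 0.20 times the starting volume |  |
| grey | 10 mM (fed, over 40 h) | 0.040 mM | the fed solution adds 0.20 times the starting volume | 40 h |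
| teal | 15 mM (fed, over 20 h) | 0.12 mM | the fed solution adds 0.20 times the starting volume | 40 h |
| amber | 2.5 mM (fed, over 40 h) | 0.12 mM | the fed solution adds 0.20 times the starting volume | 40 h |
| red | 10 mM (fed, over 40 h) | 0.12 mM | the fed solution adds 0.20 times the starting volume | 40 h |

| run | time / h | product / % |
|---|---|---|
| south-east | 3.00 | 2.0 |
| south-east | 6.00 | 4.8 |
| south-east | 12.0 | 17.4 |
| south-east | 20.0 | 34.0 |
| south-east | 40.0 | 82.5 |
| north-east | 3.00 | 1.1 |
| north-east | 6.00 | 4.2 |
| north-east | 12.0 | 12.1 |
| north-east | 20.0 | 23.4 |
| north-east | 40.0 | 52.8 |
| north-west | 4.00 | 0.9 |
| north-west | 10.0 | 6.7 |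
| north-west | 20.0 | 15.7 |
| north-west | 30.0 | 28.6 |
| north-west | 40.0 | 41.2 |

(scatter of a reading: 0.5 percentage points)

1. the flasks by amount of product, in percent of the substrate charged, highest first, at 40 h (grey / teal / amber / red)
2. the same order at 8.0 h (grey / teal / amber / red)
3. the amount of product, in percent of the substrate charged of the flask you put first, at 40 h
4. the amount of product, in percent of the substrate charged of the flask you put last, at 40 h

- amounts are per litre of the starting volume; all of the dose is in the solution fed
- steps under discussion: substrate + free catalyst -> catalyst intermediate A; catalyst intermediate A <-> catalyst intermediate B; catalyst intermediate B <-> free catalyst + product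
- percentages count the whole charge, also what has not yet gone in

The south-east run has amber's catalyst charge. Between 20.0 h and 40.0 h its product rises at

rate = 0.0897 mM h⁻¹, or 0.748 h⁻¹ per catalyst,

about as fast as the feed of 0.0925 mM h⁻¹. At 40.0 h the south-east reading puts 0.647 mM of the charge short of product, so

τ = unconverted / rate = 7.22 h.

This is the clearing time: standing substrate over its rate of turnover, a pseudo-first-order time, scaling inversely with catalyst at a fixed busy share. Under a steady feed and with τ held constant, the unconverted share of the charge at the end of dosing is

(τ / dosing time)(1 − exp(−dosing time / τ)).

For amber the exponential is negligible, since 40 h is far longer than τ, and this first estimate gives 18.1% unconverted.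

The weak link is that the south-east run turns over faster per catalyst than amber's feed of 0.521 h⁻¹. Taking the north-east reading, 2.94 h⁻¹ per catalyst, as a working ceiling, the estimated busy share is 25.4% in the south-east run but 17.7% in amber. Correcting for the free share:

τ(amber) = 6.54 h, so this reckoning, which is separate from the forecast, estimates amber's product at 83.7%.

The forecast gives amber > teal > red > grey at 40 h, teal > amber > red > grey at 8.0 h, top 84% and low 35%. Its ground is that the runs look like “simple saturable turnover with a short lag”.

The flasks give amber > teal > red > grey at 40 h and teal > amber > red > grey at 8.0 h, with amber at 84.1% and grey at 35.2%, so the forecast held. At 40.0 h, amber's free catalyst stands at 83.2% of the catalyst charged. Amber's product has moved by 5 points at a free catalyst charge of 0.0917 mM, and τ(amber), scaled inversely to that charge, adds 5.1 percentage points to the estimated unconverted share.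

    substrate + free catalyst → catalyst intermediate A (k = 32.0 M⁻¹ min⁻¹)
    catalyst intermediate A ⇌ catalyst intermediate B (K = 2.60, k = 1.40 min⁻¹)
    catalyst intermediate B ⇌ free catalyst + product (K = 0.0440 M, k = 0.100 min⁻¹)

For a neighbour of amber charged with 0.030 mM of free catalyst, the south-east τ scaled inversely with catalyst, its busy share taken unchanged, gives τ = 28.9 h against a dosing time of 40 h, so the exponential is kept and the estimate is 54.1% unconverted. The computed neighbour holds 53.6% substrate and 46.0% product at 40.0 h.

(The data stem from a simulated flask with constants of no real substance.)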